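**Retrosynthetic overview**
- Target 12 is cut at the CH2–CH2 bond next to the ester oxygen into two redox-active esters: 5 (from β-caryophyllonic acid) and 11 (from O-linoleoylglycolic acid). They are joined by a Ni-electrocatalytic doubly decarboxylative C(sp3)–C(sp3) coupling, a union of two like-polarity carbons through radicals.
- Enabling feature: the bond lies in the unbranched O–CH2–CH2–CH2–C(=CH2) tether. One carbon is the primary CH2 on the ester oxygen (an oxygen-stabilised acyloxymethyl radical, carried by a glycolate CO2H). The other is the primary CH2 homoallylic to the exocyclic methylene on the cyclobutane (carried by the CO2H of caryophyllonic acid). Neither is stereogenic, and the ring stereocentres are three and four bonds away.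
- 5 comes from acid 4, which comes from keto aldehyde 3, made by selective ozonolysis of the endocyclic C4=C5 alkene of (−)-β-caryophyllene 1 (caryophyllane numbering).
- 11 comes from acid 10, which comes from tert-butyl ester 9, made from linoleic acid 6 and tert-butyl bromoacetate 7.
- No ring is formed. The cyclobutane and both stereocentres come intact from 1; its nine-membered ring is opened in step 1.

Key step: step 7

Remark: the (1S,2R)-cyclobutane of the target corresponds to C9 (S) and C1 (R) of natural (−)-β-caryophyllene, which is taken as the chiral-pool source in high isomeric purity.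

Step 1
Reactants: 1 (−)-β-caryophyllene
Product: 3 4-[(1S,2R)-3,3-dimethyl-2-(3-oxobutyl)cyclobutyl]pent-4-enal, via secondary ozonide 2 (not isolated)
Conditions: O3 (1.0 equiv, metered), CH2Cl2, −78 °C; then PPh3, −78 °C → rt
Reagents that add atoms: ozone, [O-][O+]=O
Why: Criegee ozonolysis should be much faster at the strained, trisubstituted endocyclic E-alkene than at the exocyclic 1,1-disubstituted methylene, so one equivalent should cleave only C4=C5 to the methyl ketone and the aldehyde after PPh3 reduction of the ozonide, with both ring stereocentres carried over unchanged.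

Step 2
Reactants: 3 4-[(1S,2R)-3,3-dimethyl-2-(3-oxobutyl)cyclobutyl]pent-4-enal
Product: 4 4-[(1S,2R)-3,3-dimethyl-2-(3-oxobutyl)cyclobutyl]pent-4-enoic acid (β-caryophyllonic acid)
Conditions: NaClO2, NaH2PO4, 2-methyl-2-butene (excess), t-BuOH/H2O, 0 °C → rt
Reagents that add atoms: sodium chlorite, [Na+].[O-]Cl=O
Why: Pinnick oxidation converts the aldehyde selectively to the acid, the methyl ketone is inert, and the excess 2-methyl-2-butene traps HOCl so that the 1,1-disubstituted alkene should survive.

Step 3
Reactants: 4 4-[(1S,2R)-3,3-dimethyl-2-(3-oxobutyl)cyclobutyl]pent-4-enoic acid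
Product: 5 1,3-dioxoisoindolin-2-yl 4-[(1S,2R)-3,3-dimethyl-2-(3-oxobutyl)cyclobutyl]pent-4-enoate
Conditions: N-hydroxyphthalimide, DIC, DMAP (cat.), CH2Cl2, rt
Reagents that add atoms: N-hydroxyphthalimide, ON1C(=O)c2ccccc2C1=O
Why: Carbodiimide (Steglich-type) esterification under neutral conditions should give the redox-active N-acyloxyphthalimide without touching the ketone, the alkene or the stereocentres.

Step 4
Reactants: 6 linoleic acid; 7 tert-butyl bromoacetate
Product: 9 2-(tert-butoxy)-2-oxoethyl (9Z,12Z)-octadeca-9,12-dienoate, via cesium linoleate 8 (not isolated)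
Conditions: Cs2CO3, DMF, rt
Reagents that add atoms: none
Why: SN2 O-alkylation of the cesium carboxylate by the activated α-bromo ester is a reliable ester synthesis, and the mild carbonate base should not isomerise the skipped Z,Z-diene.

Step 5
Reactants: 9 2-(tert-butoxy)-2-oxoethyl (9Z,12Z)-octadeca-9,12-dienoate
Product: 10 2-[(9Z,12Z)-octadeca-9,12-dienoyloxy]acetic acid
Conditions: TFA/CH2Cl2 (1:4), 0 °C → rt
Reagents that add atoms: none
Why: Acidolysis of the tert-butyl ester through the tert-butyl cation should leave the primary acyloxy ester and the disubstituted Z-alkenes untouched, as in routine tert-butyl and Boc removals on polyunsaturated lipids.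

Step 6
Reactants: 10 2-[(9Z,12Z)-octadeca-9,12-dienoyloxy]acetic acid
Product: 11 1,3-dioxoisoindolin-2-yl 2-[(9Z,12Z)-octadeca-9,12-dienoyloxy]acetate
Conditions: N-hydroxyphthalimide, DIC, DMAP (cat.), CH2Cl2, 0 °C → rt
Reagents that add atoms: N-hydroxyphthalimide, ON1C(=O)c2ccccc2C1=O
Why: The same carbodiimide esterification as in step 3 should give the redox-active ester of the α-acyloxy acid, with the internal linoleate ester inert.

Step 7
Reactants: 5 1,3-dioxoisoindolin-2-yl 4-[(1S,2R)-3,3-dimethyl-2-(3-oxobutyl)cyclobutyl]pent-4-enoate; 11 1,3-dioxoisoindolin-2-yl 2-[(9Z,12Z)-octadeca-9,12-dienoyloxy]acetate (3 equiv)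
Product: 12 4-[(1S,2R)-3,3-dimethyl-2-(3-oxobutyl)cyclobutyl]pent-4-en-1-yl (9Z,12Z)-octadeca-9,12-dienoate (IN0146)
Conditions: NiCl2·6H2O (20 mol%), 2,2′:6′,2″-terpyridine (20 mol%), AgNO3 (0.3 equiv, Ag-nanoparticle-coated cathode), Mg(+)/RVC(−), undivided cell, NMP, rt, constant current; dilute aq. HCl work-up
Reagents that add atoms: none
Why: Low-valent Ni generated at the cathode transfers an electron to each N-acyloxyphthalimide, which fragments to phthalimide anion, CO2 and a carbon radical (the primary homoallylic radical from 5 and the acyloxymethyl radical from 11); one radical is held as alkyl–Ni, the second adds to give a dialkyl–Ni(III) that reductively eliminates the CH2–CH2 bond, while the Mg anode supplies the electrons. The closest known reaction type is the Ni-electrocatalytic doubly decarboxylative C(sp3)–C(sp3) cross-coupling of two redox-active esters, which is established for primary alkyl and α-oxygenated partners, and α-acyloxyalkyl–nickel species are viable intermediates in Ni-catalysed couplings of 1-haloalkyl esters. No ring is closed and no stereocentre is created; the two cyclobutane stereocentres lie three and four bonds from the radical carbon and are not touched. The step needs cross- over homo-coupling, which is addressed by the threefold excess of the cheaper ester 11 and by the electronic difference between the oxygen-stabilised acyloxymethyl radical and the unstabilised primary radical; the symmetrical homodimers differ in polarity from 12 and should separate on silica. Rearrangement of the homoallyl radical through its cyclopropylcarbinyl isomer is degenerate here (it only exchanges the two CH2 groups), and the mild cathodic potential should leave the methyl ketone, the ester, the 1,1-disubstituted alkene and the skipped Z,Z-diene intact.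

**Compound list**
1 | (−)-β-caryophyllene, (1R,4E,9S)-4,11,11-trimethyl-8-methylidenebicyclo[7.2.0]undec-4-ene | C/C1=C\CCC(=C)[C@H]2CC(C)(C)[C@@H]2CC1 | starting material
2 | secondary ozonide (1,2,4-trioxolane) across C4/C5 of 1, diastereomer mixture at the two acetal carbons | CC12OC(CCC(=C)[C@H]3CC(C)(C)[C@@H]3CC1)OO2 | intermediate (not isolated)
3 | 4-[(1S,2R)-3,3-dimethyl-2-(3-oxobutyl)cyclobutyl]pent-4-enal | C=C(CCC=O)[C@H]1CC(C)(C)[C@@H]1CCC(C)=O | intermediate
4 | 4-[(1S,2R)-3,3-dimethyl-2-(3-oxobutyl)cyclobutyl]pent-4-enoic acid (β-caryophyllonic acid) | C=C(CCC(=O)O)[C@H]1CC(C)(C)[C@@H]1CCC(C)=O | intermediate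
5 | 1,3-dioxoisoindolin-2-yl 4-[(1S,2R)-3,3-dimethyl-2-(3-oxobutyl)cyclobutyl]pent-4-enoate | C=C(CCC(=O)ON1C(=O)c2ccccc2C1=O)[C@H]3CC(C)(C)[C@@H]3CCC(C)=O | intermediate
6 | linoleic acid, (9Z,12Z)-octadeca-9,12-dienoic acid | CCCCC/C=C\C/C=C\CCCCCCCC(=O)O | starting material
7 | tert-butyl bromoacetate | BrCC(=O)OC(C)(C)C | starting material
8 | cesium (9Z,12Z)-octadeca-9,12-dienoate | CCCCC/C=C\C/C=C\CCCCCCCC(=O)[O-].[Cs+] | intermediate (not isolated)
9 | 2-(tert-butoxy)-2-oxoethyl (9Z,12Z)-octadeca-9,12-dienoate | CCCCC/C=C\C/C=C\CCCCCCCC(=O)OCC(=O)OC(C)(C)C | intermediate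
10 | 2-[(9Z,12Z)-octadeca-9,12-dienoyloxy]acetic acid (O-linoleoylglycolic acid) | CCCCC/C=C\C/C=C\CCCCCCCC(=O)OCC(=O)O | intermediate
11 | 1,3-dioxoisoindolin-2-yl 2-[(9Z,12Z)-octadeca-9,12-dienoyloxy]acetate | CCCCC/C=C\C/C=C\CCCCCCCC(=O)OCC(=O)ON1C(=O)c2ccccc2C1=O | intermediate
12 | 4-[(1S,2R)-3,3-dimethyl-2-(3-oxobutyl)cyclobutyl]pent-4-en-1-yl (9Z,12Z)-octadeca-9,12-dienoate (IN0146) | C=C(CCCOC(=O)CCCCCCC/C=C\C/C=C\CCCCC)[C@H]1CC(C)(C)[C@@H]1CCC(C)=O | target

**Step count and risks**
Total step count: 7. Longest linear sequence: 4 steps (steps 1, 2, 3, 7, or equally steps 4, 5, 6, 7).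

Steps most likely to fail:

Step 7. Homocoupling of each radical may outrun the cross-coupling, and the alkyl radicals may abstract hydrogen from the bis-allylic position of the linoleoyl chain, with loss of the Z,Z-geometry, or be reduced before C–C bond formation. The fallback gives up the convergent C–C coupling and sets out from keto aldehyde 3. Chemoselective reduction of the aldehyde beside the methyl ketone (NaBH4, EtOH/CH2Cl2, −78 °C) should give 4-[(1R,4S)-4-(5-hydroxypent-1-en-2-yl)-2,2-dimethylcyclobutyl]butan-2-one F1. Steglich esterification of this alcohol with linoleic acid 6 (EDC·HCl, DMAP, CH2Cl2, rt) comes back to the route at target 12.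

Step 1. Ozone may also attack the exocyclic methylene once conversion is high, and reduction of the ozonide may be incomplete. The fallback sets out from 1. Catalytic dihydroxylation (OsO4 cat., NMO, acetone/H2O, 0 °C) should be selective for the strained trisubstituted alkene and give, by attack on the exposed face, (1R,4R,5R,9S)-4,11,11-trimethyl-8-methylidenebicyclo[7.2.0]undecane-4,5-diol F2; the configuration at C4 and C5 is immaterial. Glycol cleavage (NaIO4, THF/H2O, rt) comes back to the route at keto aldehyde 3.

Step 5. The acid may cause migration or E/Z isomerisation of the skipped diene, and the tert-butyl cation may alkylate the alkenes. The fallback sets out from linoleic acid 6. Alkylation of its cesium salt with allyl bromoacetate (Cs2CO3, DMF, rt) should give 2-oxo-2-(prop-2-en-1-yloxy)ethyl (9Z,12Z)-octadeca-9,12-dienoate F3. Neutral Pd-catalysed deallylation (Pd(PPh3)4 cat., morpholine, THF, rt) through the π-allyl complex comes back to the route at acid 10.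

Further compounds
F1 | step 7 | 4-[(1R,4S)-4-(5-hydroxypent-1-en-2-yl)-2,2-dimethylcyclobutyl]butan-2-one | C=C(CCCO)[C@H]1CC(C)(C)[C@@H]1CCC(C)=O
F2 | step 1 | (1R,4R,5R,9S)-4,11,11-trimethyl-8-methylidenebicyclo[7.2.0]undecane-4,5-diol | C[C@]1(O)[C@H](O)CCC(=C)[C@H]2CC(C)(C)[C@@H]2CC1
F3 | step 5 | 2-oxo-2-(prop-2-en-1-yloxy)ethyl (9Z,12Z)-octadeca-9,12-dienoate | CCCCC/C=C\C/C=C\CCCCCCCC(=O)OCC(=O)OCC=C
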